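Count in fractions of the charge per hour. The south and south-west runs, with different starting material, stand at 10.8% and 10.5% after 8.00 h, so I use their pooled curve for the flask, which has their solid reagent and free catalyst.

in all of them: free catalyst 0.25 mM
- south: starting material 0.025 M; solid reagent 0.125 M; run made earlier
- south-west: starting material 0.038 M; solid reagent 0.125 M; run made earlier
- west: starting material 0.050 M; solid reagent 0.19 M; run made earlier
- flask: starting material 0.050 M; solid reagent 0.125 M

| run | time / h | product / % | starting material / % |
|---|---|---|---|
| south | 2.00 | 3.1 | 96.4 |
| south | 4.00 | 7.3 | 93.1 |
| south | 5.00 | 8.6 | 91.4 |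
| south | 8.00 | 10.8 | 88.9 |
| south-west | 2.00 | 3.3 | 97.0 |
| south-west | 4.00 | 6.7 | 92.9 |
| south-west | 5.00 | 8.3 | 91.7 |
| south-west | 8.00 | 10.5 | 90.2 |
| west | 0.500 | 0.1 | 99.6 |
| west | 1.33 | 1.6 | 98.4 |
| west | 3.00 | 4.3 | 95.4 |
| west | 8.00 | 10.5 | 89.6 |

(each reading ± 0.3 percentage points)

- as a solid, counted per litre of solution: solid reagent
- the numbers in the tables scatter by 0.3 percentage points (one standard deviation)
- at the start none of the solid reagent is in solution
- no earlier run changes the charge of free catalyst; that part of a forecast is a guess

1. apparent order in free catalyst when 5.0% of the starting material are converted (percent change of the rate of making product for one percent more free catalyst charged)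

Order one is the zero of the scale. I assume that the catalyst charge scales the pace at each time and leaves the shape of the curve alone; that assumption is a guess. More catalyst then reaches 5.0% earlier, and a steady pace keeps the order at one. A changing pace gives:

order = one + fade × catch-up time

The pooled pace is:

0.0160 /h around 1.00 h
0.0190 /h around 3.00 h
0.00913 /h around 6.00 h

The pooled curve crosses 5.0% near the middle time, so 2.63 h is the catch-up time, the conversion reached divided by the pace there.

Fade is the fall of ln(pace) per hour. From the middle to the last window it reads 0.244 /h, which gives an order of 1.64.

That link is weak, since the pace was still rising before the middle window, by 0.0859 /h. Weighting both sides to the slope at the middle time gives: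

fade = 0.0462 /h
order = 1.12

I commit to that value. The forecast gave 0.9, within 0.5 to 1.1, on the ground that “the rate appears to be limited by the catalytic step”.

The flask gives 1.2.

    starting material + coupling partner + free catalyst → free catalyst + product (k = 284 /M²/min)
    solid reagent ⇌ coupling partner, rate k2*(cs2 - [coupling partner]) while solid is left; crystals form when [coupling partner] > cs2 (solubility = 27.0 mM, k = 0.00457 /min)
    free catalyst → spent catalyst (k = 0.00591 /min)

The flask makes product at 9.34 × 10⁻⁴ M/h when it reaches 5.0%, at 2.98 h, so its conversion over its rate is 2.68 h, beside the catch-up time of 2.63 h from the pooled readings. Divided by the flask's own 2.68 h, the excess of 0.214 over one stands for a fade of 0.0801 /h. The west run reads a climb of 0.0162 /h from 1.33 h to 3.00 h, a window ending at a reading of 4.3%, so its catch-up time reads 3.09 h; with a scatter of 0.3 percentage points on each reading, that is no firm difference from 2.63 h. With that same fade, the order of the west run reads 1.25.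

(The runs are calculated with made-up constants; the scatter is artificial.)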